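**Plan**

- Retrosynthesis: the lactone carbonyl C2 is removed as CO (bonds O1–C2 and C2–C3, with the C4–H bond), which leaves a 2-(1-arylvinyl)phenol; then the aryl–vinyl bond C4a–C4 is cut; last, the pyranone ring is opened at C5′–C6′ and O1′–C2′ back to a formyl group.
- Forward: 2,4-dihydroxy-6-methylbenzaldehyde is brominated at the future C4a, the 4-methoxy-2-pyranone ring is built on the formyl carbon, the 1-arylvinyl unit is joined by Suzuki–Miyaura coupling, and the dihydrocoumarin ring is closed last by carbonylation.
- Enabling feature: O1 sits on C8a, ortho to C4a, and C4 carries two aryl groups and one H. A Pd–H can therefore add to C4=C3 only with Pd on C3, and of the three phenol oxygens only O1 can reach C2 in a six-membered ring.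
- Stereochemistry: the single stereocenter C4 (R) is created in the last step by enantioface-selective Pd–H addition under a chiral bisphosphine; no later step can scramble it.
- Numbering: chroman-2-one atoms O1 to C8a; pyranone atoms primed.

Key step: step 9

Remark (assumption): the WingPhos antipode used is the one that gives (R)-4-aryl-3,4-dihydrocoumarins from simple 2-(1-arylvinyl)phenols. The priority order at C4 (C4a > 4-hydroxyphenyl > C3 > H) is the same here, so the same sense of induction corresponds to (4R).

**Route**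

Step 1
Reactants: 1 2,4-dihydroxy-6-methylbenzaldehyde
Product: 2 3-bromo-4,6-dihydroxy-2-methylbenzaldehyde
Conditions: N-bromosuccinimide (1.0 equiv), MeCN, −20 → 0 °C
Reagents that add atoms: N-bromosuccinimide, O=C1CCC(=O)N1Br
Why: Electrophilic aromatic bromination should take place at the carbon para to the hydrogen-bonded hydroxyl and next to the methyl group, the site at which halogenation of 2,4-dihydroxy-6-alkylbenzaldehydes is known to occur, the carbon between the two hydroxyls being the more crowded one.

Step 2
Reactants: 2 3-bromo-4,6-dihydroxy-2-methylbenzaldehyde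
Product: 3 3-bromo-4,6-bis(methoxymethoxy)-2-methylbenzaldehyde
Conditions: NaH (2.5 equiv), DMF, 0 °C; MOMCl (2.5 equiv), 0 °C → rt
Reagents that add atoms: chloromethyl methyl ether, COCCl
Why: Williamson-type O-alkylation of both sodium phenoxides should give the bis(methoxymethyl) ether, whose acetal groups cannot migrate to the benzylic alkoxide of step 3 and withstand the amide base and the quinone oxidant.

Step 3
Reactants: 3 3-bromo-4,6-bis(methoxymethoxy)-2-methylbenzaldehyde; 4 methyl (E)-3-methoxybut-2-enoate
Product: 6 rac-6-[3-bromo-4,6-bis(methoxymethoxy)-2-methylphenyl]-4-methoxy-5,6-dihydro-2H-pyran-2-one, via lithium aldolate 5 (not isolated)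
Conditions: LiN(i-Pr)2 (1.2 equiv), 4 (1.2 equiv), THF, −78 °C; then 3, −78 → 0 °C; aq. NH4Cl
Reagents that add atoms: none
Why: Vinylogous aldol addition of the lithium dienolate of 4 through its γ-carbon, followed by lactonization of the alkoxide onto the cis-disposed ester (the classical kavalactone ring synthesis), should form the C5′–C6′ and O1′–C2′ bonds; the new C6′ stereocenter arises as a racemate and is removed in step 4.

Step 4
Reactants: 6 rac-6-[3-bromo-4,6-bis(methoxymethoxy)-2-methylphenyl]-4-methoxy-5,6-dihydro-2H-pyran-2-one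
Product: 7 6-[3-bromo-4,6-bis(methoxymethoxy)-2-methylphenyl]-4-methoxy-2H-pyran-2-one
Conditions: DDQ (1.5 equiv), 1,4-dioxane, 90 °C
Reagents that add atoms: none
Why: Quinone dehydrogenation (hydride abstraction from the benzylic, oxygen-bearing C6′–H and loss of a proton from C5′), the known way from 5,6-dihydro-4-methoxy-2-pyranones to 2-pyranones, should be driven by the gain of the conjugated pyranone.

Step 5
Reactants: 8 4-ethynylphenol
Product: 9 1-ethynyl-4-(methoxymethoxy)benzene
Conditions: MOMCl (1.2 equiv), K2CO3 (2 equiv), acetone, 0 °C → rt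
Reagents that add atoms: chloromethyl methyl ether, COCCl
Why: O-Alkylation of the phenoxide (methoxymethyl ether formation) should be selective, since carbonate does not deprotonate the alkyne C–H.

Step 6
Reactants: 9 1-ethynyl-4-(methoxymethoxy)benzene
Product: 10 2-{1-[4-(methoxymethoxy)phenyl]ethenyl}-4,4,5,5-tetramethyl-1,3,2-dioxaborolane
Conditions: CuCl(SIMes) (5 mol %; SIMes = 1,3-dimesitylimidazolidin-2-ylidene), NaOt-Bu (5 mol %), B2pin2 (1.1 equiv), MeOH (2 equiv), THF, −15 °C → rt
Reagents that add atoms: bis(pinacolato)diboron, CC1(C)OB(OC1(C)C)B1OC(C)(C)C(C)(C)O1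
Why: Copper-catalysed protoboration (formal Markovnikov hydroboration) of a terminal aryl alkyne with an N-aryl carbene ligand should place boron on the internal carbon, methanol protonating the alkenylcopper intermediate.

Step 7
Reactants: 7 6-[3-bromo-4,6-bis(methoxymethoxy)-2-methylphenyl]-4-methoxy-2H-pyran-2-one; 10 2-{1-[4-(methoxymethoxy)phenyl]ethenyl}-4,4,5,5-tetramethyl-1,3,2-dioxaborolane
Product: 11 6-{4,6-bis(methoxymethoxy)-3-[1-(4-(methoxymethoxy)phenyl)ethenyl]-2-methylphenyl}-4-methoxy-2H-pyran-2-one
Conditions: Pd(OAc)2 (5 mol %), SPhos (10 mol %), K3PO4 (3 equiv), toluene/H2O 10:1, 90 °C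
Reagents that add atoms: none
Why: Suzuki–Miyaura cross-coupling with a dialkylbiarylphosphine ligand should allow oxidative addition and transmetalation at the doubly ortho-substituted C–Br bond and form C4a–C4, while phosphate in wet toluene leaves the pyranone and the acetal ethers intact.

Step 8
Reactants: 11 6-{4,6-bis(methoxymethoxy)-3-[1-(4-(methoxymethoxy)phenyl)ethenyl]-2-methylphenyl}-4-methoxy-2H-pyran-2-one
Product: 12 6-{4,6-dihydroxy-3-[1-(4-hydroxyphenyl)ethenyl]-2-methylphenyl}-4-methoxy-2H-pyran-2-one
Conditions: NaHSO4·SiO2, CH2Cl2/MeOH 20:1, rt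
Reagents that add atoms: none
Why: Acid-catalysed transacetalization of the three aryl methoxymethyl ethers to methanol on a mild solid acid should free the phenols, while the hindered 1,1-diarylethene and the vinylogous ester of the pyranone survive.

Step 9
Reactants: 12 6-{4,6-dihydroxy-3-[1-(4-hydroxyphenyl)ethenyl]-2-methylphenyl}-4-methoxy-2H-pyran-2-one
Product: 13 (4R)-7-hydroxy-4-(4-hydroxyphenyl)-6-(4-methoxy-2-oxo-2H-pyran-6-yl)-5-methylchroman-2-one
Conditions: Pd(OAc)2 (2 mol %), WingPhos (one antipode, see remark; 2.4 mol %), TsOH·H2O (10 mol %), CO (10 bar), 1,2-dichloroethane, 60 °C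
Reagents that add atoms: carbon monoxide, [C-]#[O+]
Why: A palladium hydride formed from zerovalent palladium and TsOH should add across the C4=C3 double bond with H to C4 and Pd to C3, CO then inserts into the C3–Pd bond, and the phenol oxygen on C8a attacks the acyl–palladium carbon C2 to release the lactone and regenerate the hydride. The closest known reaction is the palladium/WingPhos-catalysed asymmetric hydroesterification of 2-(1-arylvinyl)phenols, entered there from the tertiary diarylmethyl carbinols by acid-promoted dehydration, which gives 4-aryl-3,4-dihydrocoumarins. The dihydrocoumarin ring is closed by intramolecular O-acylation (6-exo attack of O1 on the acyl carbon), C2 being the only atom added. The C4 stereocenter is set in the hydropalladation, whose enantioface selection is controlled by the P-stereogenic bisphosphine and should be helped by the contrast between the flat 4-hydroxyphenyl group and the twisted, doubly ortho-substituted central ring. Regioselectivity (Pd on C3) is secured by the 1,1-diaryl substitution, which excludes a tertiary alkylpalladium, and chemoselectivity among the three phenols by geometry, since only O1 is ortho to the vinyl group. All atoms of 12 and of CO end in 13, and no later step can erode the stereocenter.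

**Compound list**

1 | 2,4-dihydroxy-6-methylbenzaldehyde | Cc1cc(O)cc(O)c1C=O | starting material
2 | 3-bromo-4,6-dihydroxy-2-methylbenzaldehyde | Cc1c(Br)c(O)cc(O)c1C=O | intermediate
3 | 3-bromo-4,6-bis(methoxymethoxy)-2-methylbenzaldehyde | Cc1c(Br)c(OCOC)cc(OCOC)c1C=O | intermediate
4 | methyl (E)-3-methoxybut-2-enoate | CO/C(C)=C/C(=O)OC | starting material
5 | lithium alkoxide of methyl (E)-5-[3-bromo-4,6-bis(methoxymethoxy)-2-methylphenyl]-5-hydroxy-3-methoxypent-2-enoate (racemic; SMILES of the neutral hydroxy ester) | COC(=O)/C=C(/OC)CC(O)c1c(C)c(Br)c(OCOC)cc1OCOC | intermediate (not isolated)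
6 | rac-6-[3-bromo-4,6-bis(methoxymethoxy)-2-methylphenyl]-4-methoxy-5,6-dihydro-2H-pyran-2-one | COC1=CC(=O)OC(C1)c1c(C)c(Br)c(OCOC)cc1OCOC | intermediate
7 | 6-[3-bromo-4,6-bis(methoxymethoxy)-2-methylphenyl]-4-methoxy-2H-pyran-2-one | COc1cc(-c2c(C)c(Br)c(OCOC)cc2OCOC)oc(=O)c1 | intermediate
8 | 4-ethynylphenol | C#Cc1ccc(O)cc1 | starting material
9 | 1-ethynyl-4-(methoxymethoxy)benzene | C#Cc1ccc(OCOC)cc1 | intermediate
10 | 2-{1-[4-(methoxymethoxy)phenyl]ethenyl}-4,4,5,5-tetramethyl-1,3,2-dioxaborolane | C=C(B1OC(C)(C)C(C)(C)O1)c1ccc(OCOC)cc1 | intermediate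
11 | 6-{4,6-bis(methoxymethoxy)-3-[1-(4-(methoxymethoxy)phenyl)ethenyl]-2-methylphenyl}-4-methoxy-2H-pyran-2-one | COc1cc(-c2c(C)c(C(=C)c3ccc(OCOC)cc3)c(OCOC)cc2OCOC)oc(=O)c1 | intermediate
12 | 6-{4,6-dihydroxy-3-[1-(4-hydroxyphenyl)ethenyl]-2-methylphenyl}-4-methoxy-2H-pyran-2-one | COc1cc(-c2c(C)c(C(=C)c3ccc(O)cc3)c(O)cc2O)oc(=O)c1 | intermediate
13 | (4R)-7-hydroxy-4-(4-hydroxyphenyl)-6-(4-methoxy-2-oxo-2H-pyran-6-yl)-5-methylchroman-2-one | COc1cc(-c2c(O)cc3c(c2C)[C@@H](c2ccc(O)cc2)CC(=O)O3)oc(=O)c1 | target

**Step count and risks**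

Total step count: 9. Longest linear sequence: 7 (steps 1 to 4 and 7 to 9).

Steps most likely to fail:

Step 9. Enantioface discrimination in the Pd–H insertion may be eroded. The methyl group on C5 and the hydroxyl on C8a force the vinyl group out of the plane of the central ring, and the insertion may become reversible before CO is taken up. The fallback sets out from 12 and comes back at 13. The same alkene would be cyclocarbonylated without chiral control (Pd(OAc)2, 1,4-bis(diphenylphosphino)butane, TsOH·H2O, CO 20 bar, toluene, 100 °C) to racemic 7-hydroxy-4-(4-hydroxyphenyl)-6-(4-methoxy-2-oxo-2H-pyran-6-yl)-5-methylchroman-2-one F1. The enantiomers would then be separated by preparative chromatography on a cellulose tris(3,5-dimethylphenylcarbamate) phase, the (4R) fraction being 13. Control of configuration thus passes from the catalyst to a separation.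

Step 7. Oxidative addition and transmetalation at the doubly ortho-substituted C–Br bond may be so slow that protodeboronation of the α-arylvinyl boronate wins. The fallback sets out from 7 and comes back at 11. Bromide 7 would be coupled under CO (Pd(OAc)2, di(1-adamantyl)-n-butylphosphine, K2CO3, CO 5 bar, toluene, 100 °C) with commercial [4-(methoxymethoxy)phenyl]boronic acid. This carbonylative Suzuki–Miyaura coupling, in which CO insertion relieves the crowding at palladium before transmetalation, should give [4,6-bis(methoxymethoxy)-3-(4-methoxy-2-oxo-2H-pyran-6-yl)-2-methylphenyl][4-(methoxymethoxy)phenyl]methanone F2. The ketone would be methylenated with Cp2Ti(μ-Cl)(μ-CH2)AlMe2 (pyridine, THF/toluene, −40 → 0 °C), which converts ketones faster than lactone carbonyls, to give 11.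

Step 4. Hydride abstraction from C6′ may be slow because the doubly ortho-substituted aryl ring cannot align with the breaking C–H bond, and the acidic hydroquinone by-product may meanwhile strip the methoxymethyl groups. The fallback sets out from 3 and comes back at 7, reaching the pyranone at the right oxidation level without a dehydrogenation. Aldehyde 3 would be added to the lithium dienolate of 2,2,6-trimethyl-4H-1,3-dioxin-4-one (LiN(i-Pr)2, THF, −78 °C) to give racemic 6-{2-[3-bromo-4,6-bis(methoxymethoxy)-2-methylphenyl]-2-hydroxyethyl}-2,2-dimethyl-4H-1,3-dioxin-4-one F3. Dess–Martin periodinane (NaHCO3, CH2Cl2) should oxidize the carbinol to 6-{2-[3-bromo-4,6-bis(methoxymethoxy)-2-methylphenyl]-2-oxoethyl}-2,2-dimethyl-4H-1,3-dioxin-4-one F4. In toluene at 110 °C F4 should lose acetone to an acylketene that closes onto the enolized aryl ketone, giving 6-[3-bromo-4,6-bis(methoxymethoxy)-2-methylphenyl]-4-hydroxy-2H-pyran-2-one F5. O-Methylation (Me2SO4, K2CO3, acetone) would then give 7.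

Further compounds
F1 | step 9 | racemic 7-hydroxy-4-(4-hydroxyphenyl)-6-(4-methoxy-2-oxo-2H-pyran-6-yl)-5-methylchroman-2-one | COc1cc(-c2c(O)cc3c(c2C)C(c2ccc(O)cc2)CC(=O)O3)oc(=O)c1
F2 | step 7 | [4,6-bis(methoxymethoxy)-3-(4-methoxy-2-oxo-2H-pyran-6-yl)-2-methylphenyl][4-(methoxymethoxy)phenyl]methanone | COc1cc(-c2c(C)c(C(=O)c3ccc(OCOC)cc3)c(OCOC)cc2OCOC)oc(=O)c1
F3 | step 4 | rac-6-{2-[3-bromo-4,6-bis(methoxymethoxy)-2-methylphenyl]-2-hydroxyethyl}-2,2-dimethyl-4H-1,3-dioxin-4-one | CC1(C)OC(=CC(=O)O1)CC(O)c1c(C)c(Br)c(OCOC)cc1OCOC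
F4 | step 4 | 6-{2-[3-bromo-4,6-bis(methoxymethoxy)-2-methylphenyl]-2-oxoethyl}-2,2-dimethyl-4H-1,3-dioxin-4-one | CC1(C)OC(=CC(=O)O1)CC(=O)c1c(C)c(Br)c(OCOC)cc1OCOC
F5 | step 4 | 6-[3-bromo-4,6-bis(methoxymethoxy)-2-methylphenyl]-4-hydroxy-2H-pyran-2-one | Oc1cc(-c2c(C)c(Br)c(OCOC)cc2OCOC)oc(=O)c1
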